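Everything rests on opening the pyran ring at its O1–C2 ether bond. C2, the quaternary allylic ether carbon with its CH2O arm, is read as the substituted carbon of a 2-methyl-2-vinyloxirane, and the cis C3=C4 bond holds the phenolic O1 next to it. In the key step the phenol of a (Z)-styryl (S)-oxirane attacks that carbon in a 6-exo-tet opening with inversion: one operation closes the pyran ring, sets the (R) quaternary centre from an epoxy alcohol of known configuration and frees the CH2OH group for feruloylation. The precursor is an acyclic aryl acetate built by Sonogashira coupling and cis-semihydrogenation.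

Key step: step 6

Assumption: (S)-2-methylglycidol, the Sharpless epoxidation product of 2-methylprop-2-en-1-ol, is taken as a commercial enantiopure starting material, and all operations from step 6 onwards are run with exclusion of light and heat.

Step 1
Reactants: 1 1-(2,4-dihydroxyphenyl)ethanone
Product: 2 4-acetyl-3-hydroxyphenyl acetate
Conditions: Ac2O (1.05 equiv), pyridine, 0 °C
Reagents that add atoms: acetic anhydride, CC(=O)OC(C)=O
Why: Chemoselective O-acylation should take place only at the 4-hydroxyl, because the 2-hydroxyl is locked in a hydrogen bond to the acetyl carbonyl; the ester masks the future O1 against benzofuran formation in step 4.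

Step 2
Reactants: 2 4-acetyl-3-hydroxyphenyl acetate
Product: 3 4-acetyl-5-hydroxy-2-iodophenyl acetate
Conditions: N-iodosuccinimide (1.05 equiv), CF3CO2H (30 mol%), MeCN, rt, dark
Reagents that add atoms: N-iodosuccinimide, O=C1CCC(=O)N1I
Why: Electrophilic aromatic iodination should go para to the free hydroxyl, the strongest donor left on the ring, because the only other activated site lies between two oxygen substituents and is the more hindered.

Step 3
Reactants: 4 (S)-2-methylglycidol
Product: 6 (S)-2-ethynyl-2-methyloxirane, via (R)-2-methyloxirane-2-carbaldehyde 5 (not isolated)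
Conditions: PhI(OAc)2 (1.1 equiv), TEMPO (10 mol%), CH2Cl2, rt; then MeOH, K2CO3, dimethyl (1-diazo-2-oxopropyl)phosphonate, 0 °C to rt; product kept as a titrated Et2O solution
Reagents that add atoms: dimethyl (1-diazo-2-oxopropyl)phosphonate, COP(=O)(OC)C(=[N+]=[N-])C(C)=O
Why: TEMPO/PhI(OAc)2 oxidation gives the epoxy aldehyde without touching the oxirane, and Ohira–Bestmann homologation in the same flask should convert it to the terminal alkyne; the quaternary stereocenter has no α-hydrogen and cannot epimerise.

Step 4
Reactants: 3 4-acetyl-5-hydroxy-2-iodophenyl acetate; 6 (S)-2-ethynyl-2-methyloxirane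
Product: 7 4-acetyl-5-hydroxy-2-{[(2S)-2-methyloxiran-2-yl]ethynyl}phenyl acetate
Conditions: Pd(PPh3)2Cl2 (3 mol%), CuI (5 mol%), Et3N (3 equiv), THF, rt, argon
Reagents that add atoms: none
Why: Sonogashira coupling of an aryl iodide at room temperature should be faster than ionisation of the propargylic oxirane by zerovalent palladium, and the acetate prevents 5-endo-dig closure of the ortho oxygen onto the alkyne.

Step 5
Reactants: 7 4-acetyl-5-hydroxy-2-{[(2S)-2-methyloxiran-2-yl]ethynyl}phenyl acetate
Product: 8 4-acetyl-5-hydroxy-2-{(Z)-2-[(2S)-2-methyloxiran-2-yl]ethenyl}phenyl acetate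
Conditions: H2 (1 atm), Pd/CaCO3 poisoned with Pb(OAc)2, quinoline, EtOAc, rt, stopped after one equivalent of H2
Reagents that add atoms: none
Why: Lindlar semihydrogenation adds both hydrogens syn on the poisoned palladium surface and should give the (Z)-alkene that brings O1 and C2 together; quinoline and uptake control limit over-reduction and oxirane hydrogenolysis.

Step 6
Reactants: 8 4-acetyl-5-hydroxy-2-{(Z)-2-[(2S)-2-methyloxiran-2-yl]ethenyl}phenyl acetate
Product: 10 1-[(2R)-7-hydroxy-2-(hydroxymethyl)-2-methyl-2H-chromen-6-yl]ethanone, via (Z)-styryl oxirane phenol 9 (not isolated)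
Conditions: pyrrolidine (1.05 equiv), CH2Cl2, 0 °C; then racemic camphor-10-sulfonic acid (15 mol%), −40 °C to 0 °C, dark
Reagents that add atoms: none
Why: Aminolysis of the activated aryl acetate frees phenol 9, and the sulfonic acid then activates the oxirane oxygen so that O1 attacks the tertiary allylic oxirane carbon from the face opposite the breaking C–O bond, the primary oxygen leaving as the CH2OH group. The closest known reaction type is the acid-catalysed intramolecular opening of 2,2-disubstituted and trisubstituted epoxides by phenols at the more substituted carbon, which gives 2,2-disubstituted chromans with inversion. The pyran ring closes in the 6-exo-tet mode, since the breaking oxirane C–O bond lies outside the new ring. The only new stereocenter, C2, is controlled by the (S) oxirane carbon carried from 4, which backside displacement inverts to (R). The step needs attack at the tertiary allylic carbon in preference to 7-endo attack at the CH2 terminus, which the positive charge developing at the substituted, alkene-conjugated carbon and the six-membered transition state secure, and the (Z) geometry from step 5 places O1 within reach. It also needs displacement to outrun free ionisation to a delocalised cation, which the low temperature, the non-polar solvent and the hydrogen bond tying the para hydroxyl to the acetyl group should favour.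

Step 7
Reactants: 10 1-[(2R)-7-hydroxy-2-(hydroxymethyl)-2-methyl-2H-chromen-6-yl]ethanone; 11 (E)-3-(4-acetoxy-3-methoxyphenyl)prop-2-enoic acid
Product: 12 [(2R)-6-acetyl-7-hydroxy-2-methyl-2H-chromen-2-yl]methyl (E)-3-(4-acetoxy-3-methoxyphenyl)prop-2-enoate
Conditions: DCC (1.2 equiv), DMAP (10 mol%), CH2Cl2, 0 °C to rt, dark
Reagents that add atoms: none
Why: In this Steglich esterification the primary alcohol should be far more reactive towards the acylpyridinium intermediate than the phenol chelated to the acetyl group, and the acetate on the acid prevents self-condensation; no stereocenter is touched.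

Step 8
Reactants: 12 [(2R)-6-acetyl-7-hydroxy-2-methyl-2H-chromen-2-yl]methyl (E)-3-(4-acetoxy-3-methoxyphenyl)prop-2-enoate
Product: 13 [(2R)-6-acetyl-7-hydroxy-2-methyl-2H-chromen-2-yl]methyl (E)-3-(4-hydroxy-3-methoxyphenyl)prop-2-enoate
Conditions: pyrrolidine (2 equiv), CH2Cl2, 0 °C, dark; dilute aqueous citric acid work-up
Reagents that add atoms: none
Why: Chemoselective aminolysis of the phenolic acetate should be much faster at 0 °C than attack on the alkyl cinnamate or conjugate addition, so the aryl ester is removed to release the target without touching C2.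

Compound list
1 | 1-(2,4-dihydroxyphenyl)ethanone | CC(=O)c1ccc(O)cc1O | starting material
2 | 4-acetyl-3-hydroxyphenyl acetate | CC(=O)Oc1ccc(C(C)=O)c(O)c1 | intermediate
3 | 4-acetyl-5-hydroxy-2-iodophenyl acetate | CC(=O)Oc1cc(O)c(C(C)=O)cc1I | intermediate
4 | (S)-2-methylglycidol, [(2S)-2-methyloxiran-2-yl]methanol | C[C@]1(CO)CO1 | starting material
5 | (R)-2-methyloxirane-2-carbaldehyde | C[C@]1(C=O)CO1 | intermediate
6 | (S)-2-ethynyl-2-methyloxirane | C[C@]1(C#C)CO1 | intermediate
7 | 4-acetyl-5-hydroxy-2-{[(2S)-2-methyloxiran-2-yl]ethynyl}phenyl acetate | C[C@]1(C#Cc2cc(C(C)=O)c(O)cc2OC(C)=O)CO1 | intermediate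
8 | 4-acetyl-5-hydroxy-2-{(Z)-2-[(2S)-2-methyloxiran-2-yl]ethenyl}phenyl acetate | C[C@]1(/C=C\c2cc(C(C)=O)c(O)cc2OC(C)=O)CO1 | intermediate
9 | 1-{2,4-dihydroxy-5-[(Z)-2-[(2S)-2-methyloxiran-2-yl]ethenyl]phenyl}ethanone | C[C@]1(/C=C\c2cc(C(C)=O)c(O)cc2O)CO1 | intermediate
10 | 1-[(2R)-7-hydroxy-2-(hydroxymethyl)-2-methyl-2H-chromen-6-yl]ethanone | OC[C@@]1(C)C=Cc2cc(C(C)=O)c(O)cc2O1 | intermediate
11 | (E)-3-(4-acetoxy-3-methoxyphenyl)prop-2-enoic acid (4-O-acetylferulic acid) | COc1cc(/C=C/C(=O)O)ccc1OC(C)=O | starting material
12 | [(2R)-6-acetyl-7-hydroxy-2-methyl-2H-chromen-2-yl]methyl (E)-3-(4-acetoxy-3-methoxyphenyl)prop-2-enoate | COc1cc(/C=C/C(=O)OC[C@@]2(C)C=Cc3cc(C(C)=O)c(O)cc3O2)ccc1OC(C)=O | intermediate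
13 | [(2R)-6-acetyl-7-hydroxy-2-methyl-2H-chromen-2-yl]methyl (E)-3-(4-hydroxy-3-methoxyphenyl)prop-2-enoate | COc1cc(/C=C/C(=O)OC[C@@]2(C)C=Cc3cc(C(C)=O)c(O)cc3O2)ccc1O | target

Total step count: 8. Longest linear sequence: 7 steps (steps 1, 2, 4, 5, 6, 7 and 8, from 1 to 13); step 3 is a one-step side branch.

Steps most likely to fail

Step 6. The tertiary C–O bond is conjugated to the alkene and the electron-rich ring, so it may ionise ahead of backside attack, or the product ether may re-ionise under acid. Either process would scramble C2; attack at the CH2 terminus (7-endo) may also compete. The fallback replaces substrate control by classical resolution. It sets out from 10 of insufficient enantiomeric purity as delivered by step 6. Acylation with (1S)-camphanic chloride (pyridine, DMAP, CH2Cl2, 0 °C) should give [(2R)-6-acetyl-7-hydroxy-2-methyl-2H-chromen-2-yl]methyl (1S,4R)-camphanate F1 together with its (2S) diastereomer F2. The two are separated by crystallisation or chromatography. Hydrolysis of F1 (LiOH, THF/H2O, 0 °C) comes back to the route at 10 in enantiopure form.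

Step 5. Hydrogenation may run past the alkene, the propargylic or allylic oxirane C–O bond may be cleaved on palladium, or uptake at the hindered triple bond may stall. The fallback sets the cis geometry before the aryl group is attached and uses no hydrogen. It sets out from 6: trans-hydroboration with pinacolborane ([Rh(cod)Cl]2, P(iPr)3, Et3N, cyclohexane, rt) should give 4,4,5,5-tetramethyl-2-{(Z)-2-[(2S)-2-methyloxiran-2-yl]ethenyl}-1,3,2-dioxaborolane F3. Suzuki–Miyaura coupling of F3 with 3 (Pd(dppf)Cl2, CsF, THF, rt) retains the alkene geometry and comes back to the route at 8.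

Step 3. The epoxy aldehyde and the epoxy alkyne are low-boiling and may be lost on isolation, and the very electrophilic aldehyde may degrade in methanolic carbonate. The fallback avoids the alkyne altogether and sets out from 4. Oxidation as in step 3 gives 5, whose CH2Cl2 solution is washed with NaHCO3, dried and added at −78 °C to Ph3P=CHI (from (iodomethyl)triphenylphosphonium iodide and NaHMDS, THF). This Stork–Zhao olefination should give the less volatile (2S)-2-[(Z)-2-iodoethenyl]-2-methyloxirane F4. Miyaura borylation of 3 (B2pin2, Pd(dppf)Cl2, KOAc, dioxane, 80 °C) gives 4-acetyl-5-hydroxy-2-(4,4,5,5-tetramethyl-1,3,2-dioxaborolan-2-yl)phenyl acetate F5. Suzuki–Miyaura coupling of F4 with F5 (Pd(dppf)Cl2, CsF, THF, rt) comes back to the route at 8, so steps 4 and 5 are bypassed.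

Further compounds
F1 | step 6 | [(2R)-6-acetyl-7-hydroxy-2-methyl-2H-chromen-2-yl]methyl (1S,4R)-4,7,7-trimethyl-3-oxo-2-oxabicyclo[2.2.1]heptane-1-carboxylate | C[C@]12CC[C@](C(=O)OC[C@@]3(C)C=Cc4cc(C(C)=O)c(O)cc4O3)(OC1=O)C2(C)C
F2 | step 6 | [(2S)-6-acetyl-7-hydroxy-2-methyl-2H-chromen-2-yl]methyl (1S,4R)-4,7,7-trimethyl-3-oxo-2-oxabicyclo[2.2.1]heptane-1-carboxylate | C[C@]12CC[C@](C(=O)OC[C@]3(C)C=Cc4cc(C(C)=O)c(O)cc4O3)(OC1=O)C2(C)C
F3 | step 5 | 4,4,5,5-tetramethyl-2-{(Z)-2-[(2S)-2-methyloxiran-2-yl]ethenyl}-1,3,2-dioxaborolane | C[C@]1(/C=C\B2OC(C)(C)C(C)(C)O2)CO1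
F4 | step 3 | (2S)-2-[(Z)-2-iodoethenyl]-2-methyloxirane | C[C@]1(/C=C\I)CO1
F5 | step 3 | 4-acetyl-5-hydroxy-2-(4,4,5,5-tetramethyl-1,3,2-dioxaborolan-2-yl)phenyl acetate | CC(=O)Oc1cc(O)c(C(C)=O)cc1B1OC(C)(C)C(C)(C)O1
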